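**Strategy.** The five-membered ring is traced back to a bicyclic lactone. Its two oxygenated ring carbons, the quaternary C–OAc and the CH–OBz, are joined through the ring CH2–CH(CH3) unit, and the acetoxymethine on the quaternary carbon is an α-oxygenated carbonyl carbon. Together they are C3, C6 and C2 of 3-hydroxy-2-pyranone. A base-catalysed Diels–Alder reaction of this pyranone with (E)-1-propenyl phenyl sulfone (a propene equivalent) joins CH2 to the carbinol carbon and CH(CH3) to the O–CH carbon in one operation and sets the quaternary and methyl stereocentres. The cyclohexene so formed is later contracted by glycol cleavage and aldol re-closure.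

Key step: step 2

Assumption: the pseudoenantiomer of the 6'-hydroxy cinchona catalyst in step 2 is chosen for the absolute sense drawn; the configuration of the secondary alcohol made in step 5 is irrelevant, because that carbon becomes an aldehyde in step 6.

**Step 1**
Reactants: 1 allyl phenyl sulfone
Product: 2 (E)-1-propenyl phenyl sulfone
Conditions: DBU (cat.), MeCN, rt
Reagents that add atoms: none
Why: Base-catalysed prototropic isomerisation of an allyl sulfone; the conjugated internal E-alkene should be the thermodynamic product.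

**Step 2**
Reactants: 2 (E)-1-propenyl phenyl sulfone; 3 3-hydroxy-2H-pyran-2-one
Product: 4 (1S,4R,7S,8R)-4-hydroxy-7-methyl-8-(phenylsulfonyl)-2-oxabicyclo[2.2.2]oct-5-en-3-one
Conditions: 9-O-benzylcupreidine (10 mol %; or its pseudoenantiomer 9-O-benzylcupreine), EtOAc, rt
Reagents that add atoms: none
Why: The amine deprotonates the 3-OH of 3, and the ion-paired 3-oxidopyranone is an electron-rich diene whose C6 attacks the methyl-bearing β-carbon of the vinyl sulfone while the sulfonyl-bearing α-carbon closes onto C3, a concerted but asynchronous [4+2] cycloaddition (Michael/aldol-like in the limit). The closest known reaction type is the base-catalysed Diels–Alder reaction of 3-hydroxy-2-pyranones with electron-poor alkenes. The cyclohexene ring of the bicyclo[2.2.2] lactone is closed by the cycloaddition itself (a 6-exo-trig carbanion-to-ketone closure if it runs stepwise), at a temperature below that of CO2 loss. The two bridgeheads (tertiary carbinol and O–CH) are fixed by suprafacial addition across the planar diene, the methyl stereocentre by retention of the E geometry with the sulfonyl group endo (methyl syn to the lactone bridge), and the absolute sense by the chiral ammonium ion pair. The step needs regioselectivity, which polarisation secures: C6 is the nucleophilic terminus of the 3-oxido diene and the β-carbon of the sulfone is the electrophilic one.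

**Step 3**
Reactants: 4 sulfonyl lactone
Product: 5 (1R,4R,7R)-4-hydroxy-7-methyl-2-oxabicyclo[2.2.2]oct-5-en-3-one
Conditions: Na(Hg) (6 %), Na2HPO4, MeOH/THF, −20 °C
Reagents that add atoms: none
Why: Reductive desulfonylation; the β-oxygen sits on a bridgehead, so Julia-type elimination (an anti-Bredt alkene) is excluded and the carbon is simply protonated, and the low temperature protects the lactone from CO2 extrusion.

**Step 4**
Reactants: 5 bicyclic lactone
Product: 6 (1R,4R,5R)-1,4-dihydroxy-N-methoxy-N,5-dimethylcyclohex-2-ene-1-carboxamide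
Conditions: MeNHOMe·HCl, i-PrMgCl, THF, −20 to 0 °C
Reagents that add atoms: N,O-dimethylhydroxylamine hydrochloride (CNOC.Cl)
Why: Weinreb aminolysis of the strained bridged lactone by the magnesium amide (acyl–oxygen cleavage, no stereocentre touched); the α-hydroxy amide is inert to periodate and is a latent aldehyde.

**Step 5**
Reactants: 6 cyclohexenediol amide
Product: 8 (1R,3R,4R,5R)-1,3,4-trihydroxy-N-methoxy-N,5-dimethylcyclohexane-1-carboxamide, via B-alkyl-9-BBN adduct 7 (not isolated)
Conditions: 9-BBN, THF, 60 °C; then H2O2, aq. NaOH, 0 °C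
Reagents that add atoms: hydrogen peroxide (OO)
Why: Hydroboration–oxidation; the bulky borane should place boron on the alkene carbon remote from the quaternary carbinol and anti to the allylic OH, giving the vicinal diol (its new configuration is of no consequence).

**Step 6**
Reactants: 8 triol amide
Product: 9 (2R,4R)-2-hydroxy-N-methoxy-N,4-dimethyl-5-oxo-2-(2-oxoethyl)pentanamide (in equilibrium with the five-membered lactol of the tertiary OH)
Conditions: NaIO4, THF/H2O, 0 °C
Reagents that add atoms: none
Why: Malaprade glycol cleavage of the only 1,2-diol cuts the ring bond that is not wanted in the target; the tertiary α-hydroxy amide has no vicinal OH and survives.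

**Step 7**
Reactants: 9 dialdehyde
Product: 10 (1R,2S,3S,4R)-2-formyl-1,3-dihydroxy-N-methoxy-N,4-dimethylcyclopentane-1-carboxamide
Conditions: MgBr2·OEt2, i-Pr2NEt, CH2Cl2, −40 to 0 °C
Reagents that add atoms: none
Why: Intramolecular aldol reaction (5-enolexo) by soft enolisation of the unbranched CH2–CHO, the α-branched aldehyde being held as the lactolate and enolising more slowly; in the closed transition state divalent magnesium should bridge the enolate oxygen, the acceptor carbonyl and the tertiary alkoxide, which puts the new OH and the CHO cis to each other and to the tertiary oxygen, anti to the amide carbon and the methyl group.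

**Step 8**
Reactants: 10 β-hydroxy aldehyde
Product: 11 (1R,2S,3S,4R)-2-(dimethoxymethyl)-1,3-dihydroxy-N-methoxy-N,4-dimethylcyclopentane-1-carboxamide
Conditions: HC(OMe)3, MeOH, PPTS, rt
Reagents that add atoms: trimethyl orthoformate (COC(OC)OC); methanol (CO)
Why: Acetalisation under mild acid masks the elimination-prone β-hydroxy aldehyde for the hydride, allylation and metathesis steps; neither hydroxyl can form a cyclic acetal with it (four-membered rings).

**Step 9**
Reactants: 11 acetal diol
Product: 12 (1R,2S,3S,4R)-2-(dimethoxymethyl)-1-hydroxy-1-[methoxy(methyl)carbamoyl]-4-methylcyclopentan-3-yl benzoate (ring locants as in 11)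
Conditions: BzCl, pyridine, DMAP (cat.), CH2Cl2, 0 °C to rt
Reagents that add atoms: benzoyl chloride (O=C(Cl)c1ccccc1)
Why: Acylation of the secondary alcohol; the hindered tertiary alcohol should not react under these conditions.

**Step 10**
Reactants: 12 benzoate amide
Product: 13 (1R,2S,3S,4R)-2-(dimethoxymethyl)-1-formyl-1-hydroxy-4-methylcyclopentan-3-yl benzoate
Conditions: Cp2Zr(H)Cl, THF, rt
Reagents that add atoms: none
Why: Schwartz-reagent reduction of a Weinreb amide stops at the aldehyde through a stable zirconated hemiaminal and should leave the benzoate and the acetal untouched.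

**Step 11**
Reactants: 13 α-hydroxy aldehyde
Product: 14 (1R,2S,3S,4R)-2-(dimethoxymethyl)-1-hydroxy-1-[(1R,2R)-1-hydroxy-2-methylbut-3-en-1-yl]-4-methylcyclopentan-3-yl benzoate
Conditions: (E)-crotyl-Bpin, (R)-TRIP phosphoric acid (10 mol %), toluene, −30 °C
Reagents that add atoms: (E)-crotylboronic acid pinacol ester (C/C=C/CB1OC(C)(C)C(C)(C)O1)
Why: Chiral-phosphoric-acid-catalysed crotylboration through a Zimmerman–Traxler chair; the E-crotyl geometry gives the anti OH/CH3 pair, and the catalyst is expected to direct attack to the Re face of the aldehyde (the antipodal acid is used if the sense proves reversed for this hindered aldehyde).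

**Step 12**
Reactants: 14 diol
Product: 15 (1R,2S,3S,4R)-1-acetoxy-1-[(1R,2R)-1-acetoxy-2-methylbut-3-en-1-yl]-2-(dimethoxymethyl)-4-methylcyclopentan-3-yl benzoate
Conditions: Ac2O, DMAP, Et3N, CH2Cl2, 40 °C
Reagents that add atoms: acetic anhydride (CC(=O)OC(C)=O)
Why: DMAP-catalysed (Steglich-type) acetylation, forcing enough for the tertiary alcohol; any prior acyl migration between the two vicinal oxygens ends in the same diacetate.

**Step 13**
Reactants: 16 prenylmagnesium chloride
Product: 17 3,3-dimethylpent-4-en-2-one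
Conditions: Ac2O, THF, −78 °C (inverse addition)
Reagents that add atoms: acetic anhydride (CC(=O)OC(C)=O)
Why: Acylation of an allylic Grignard reagent with allylic transposition (SE2′), which places the acetyl group on the tertiary carbon; low temperature and inverse addition prevent a second addition.

**Step 14**
Reactants: 15 terminal alkene; 17 3,3-dimethylpent-4-en-2-one (excess)
Product: 18 (1R,2S,3S,4R)-1-acetoxy-1-[(1R,2R,3E)-1-acetoxy-2,5,5-trimethyl-6-oxohept-3-en-1-yl]-2-(dimethoxymethyl)-4-methylcyclopentan-3-yl benzoate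
Conditions: second-generation Hoveyda–Grubbs catalyst (10 mol %), CH2Cl2, 40 °C
Reagents that add atoms: none
Why: Olefin cross-metathesis; the partner with the quaternary allylic carbon cannot homodimerise, and the E-alkene is the thermodynamic product.

**Step 15**
Reactants: 18 dimethyl acetal
Product: 19 (1R,2S,3S,4R)-1-acetoxy-1-[(1R,2R,3E)-1-acetoxy-2,5,5-trimethyl-6-oxohept-3-en-1-yl]-2-formyl-4-methylcyclopentan-3-yl benzoate
Conditions: aq. TFA, CH2Cl2, 0 °C
Reagents that add atoms: water (O)
Why: Acetal hydrolysis under mild acid leaves the three esters and the ketone intact; the aldehyde is used at once.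

**Step 16**
Reactants: 19 aldehyde
Product: 20 target, (1R,2S,3S,4R)-1-acetoxy-1-[(1R,2R,3E)-1-acetoxy-2,5,5-trimethyl-6-oxohept-3-en-1-yl]-4-methyl-2-[(E)-2-methyl-3-oxoprop-1-en-1-yl]cyclopentan-3-yl benzoate
Conditions: Ph3P=C(CH3)CHO, toluene, 80 °C
Reagents that add atoms: 2-(triphenylphosphoranylidene)propanal (CC(C=O)=P(c1ccccc1)(c1ccccc1)c1ccccc1)
Why: Wittig reaction with a stabilised, non-basic ylide should give the (E)-2-methyl enal; the hindered α-quaternary methyl ketone should not react.

**Compound list**

1 | allyl phenyl sulfone | C=CCS(=O)(=O)c1ccccc1 | starting material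
2 | (E)-1-propenyl phenyl sulfone | C/C=C/S(=O)(=O)c1ccccc1 | intermediate
3 | 3-hydroxy-2H-pyran-2-one | OC1=CC=COC1=O | starting material
4 | (1S,4R,7S,8R)-4-hydroxy-7-methyl-8-(phenylsulfonyl)-2-oxabicyclo[2.2.2]oct-5-en-3-one (methyl syn to the lactone bridge, sulfonyl anti) | O=C1O[C@H]2C=C[C@]1(O)[C@H](S(=O)(=O)c3ccccc3)[C@H]2C | intermediate
5 | (1R,4R,7R)-4-hydroxy-7-methyl-2-oxabicyclo[2.2.2]oct-5-en-3-one | O=C1O[C@H]2C=C[C@]1(O)C[C@H]2C | intermediate
6 | (1R,4R,5R)-1,4-dihydroxy-N-methoxy-N,5-dimethylcyclohex-2-ene-1-carboxamide | CON(C)C(=O)[C@@]1(O)C[C@@H](C)[C@@H](O)C=C1 | intermediate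
7 | B-alkyl-9-BBN adduct of 6 (boron on C3, trans to the 4-OH; hydroxyls drawn free) | CON(C)C(=O)[C@@]1(O)C[C@@H](C)[C@@H](O)[C@H](B2C3CCCC2CCC3)C1 | intermediate
8 | (1R,3R,4R,5R)-1,3,4-trihydroxy-N-methoxy-N,5-dimethylcyclohexane-1-carboxamide | CON(C)C(=O)[C@@]1(O)C[C@@H](C)[C@@H](O)[C@H](O)C1 | intermediate
9 | (2R,4R)-2-hydroxy-N-methoxy-N,4-dimethyl-5-oxo-2-(2-oxoethyl)pentanamide | CON(C)C(=O)[C@@](O)(C[C@@H](C)C=O)CC=O | intermediate
10 | (1R,2S,3S,4R)-2-formyl-1,3-dihydroxy-N-methoxy-N,4-dimethylcyclopentane-1-carboxamide | CON(C)C(=O)[C@@]1(O)C[C@@H](C)[C@H](O)[C@@H]1C=O | intermediate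
11 | (1R,2S,3S,4R)-2-(dimethoxymethyl)-1,3-dihydroxy-N-methoxy-N,4-dimethylcyclopentane-1-carboxamide | CON(C)C(=O)[C@@]1(O)C[C@@H](C)[C@H](O)[C@@H]1C(OC)OC | intermediate
12 | (1R,2S,3S,4R)-2-(dimethoxymethyl)-1-hydroxy-1-[methoxy(methyl)carbamoyl]-4-methylcyclopentan-3-yl benzoate | CON(C)C(=O)[C@@]1(O)C[C@@H](C)[C@H](OC(=O)c2ccccc2)[C@@H]1C(OC)OC | intermediate
13 | (1R,2S,3S,4R)-2-(dimethoxymethyl)-1-formyl-1-hydroxy-4-methylcyclopentan-3-yl benzoate | O=C[C@@]1(O)C[C@@H](C)[C@H](OC(=O)c2ccccc2)[C@@H]1C(OC)OC | intermediate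
14 | (1R,2S,3S,4R)-2-(dimethoxymethyl)-1-hydroxy-1-[(1R,2R)-1-hydroxy-2-methylbut-3-en-1-yl]-4-methylcyclopentan-3-yl benzoate | O[C@H]([C@H](C)C=C)[C@@]1(O)C[C@@H](C)[C@H](OC(=O)c2ccccc2)[C@@H]1C(OC)OC | intermediate
15 | (1R,2S,3S,4R)-1-acetoxy-1-[(1R,2R)-1-acetoxy-2-methylbut-3-en-1-yl]-2-(dimethoxymethyl)-4-methylcyclopentan-3-yl benzoate | CC(=O)O[C@H]([C@H](C)C=C)[C@@]1(OC(C)=O)C[C@@H](C)[C@H](OC(=O)c2ccccc2)[C@@H]1C(OC)OC | intermediate
16 | prenylmagnesium chloride (3-methylbut-2-en-1-ylmagnesium chloride) | CC(C)=CC[Mg]Cl | starting material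
17 | 3,3-dimethylpent-4-en-2-one | C=CC(C)(C)C(C)=O | intermediate
18 | (1R,2S,3S,4R)-1-acetoxy-1-[(1R,2R,3E)-1-acetoxy-2,5,5-trimethyl-6-oxohept-3-en-1-yl]-2-(dimethoxymethyl)-4-methylcyclopentan-3-yl benzoate | CC(=O)O[C@H]([C@H](C)/C=C/C(C)(C)C(C)=O)[C@@]1(OC(C)=O)C[C@@H](C)[C@H](OC(=O)c2ccccc2)[C@@H]1C(OC)OC | intermediate
19 | (1R,2S,3S,4R)-1-acetoxy-1-[(1R,2R,3E)-1-acetoxy-2,5,5-trimethyl-6-oxohept-3-en-1-yl]-2-formyl-4-methylcyclopentan-3-yl benzoate | CC(=O)O[C@H]([C@H](C)/C=C/C(C)(C)C(C)=O)[C@@]1(OC(C)=O)C[C@@H](C)[C@H](OC(=O)c2ccccc2)[C@@H]1C=O | intermediate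
20 | (1R,2S,3S,4R)-1-acetoxy-1-[(1R,2R,3E)-1-acetoxy-2,5,5-trimethyl-6-oxohept-3-en-1-yl]-4-methyl-2-[(E)-2-methyl-3-oxoprop-1-en-1-yl]cyclopentan-3-yl benzoate | CC(=O)O[C@H]([C@H](C)/C=C/C(C)(C)C(C)=O)[C@@]1(OC(C)=O)C[C@@H](C)[C@H](OC(=O)c2ccccc2)[C@@H]1/C=C(\C)C=O | target

**Step count.** 16 steps in total; longest linear sequence 15 steps (steps 1–12 and 14–16).

**Steps most likely to fail**

Step 2. The β-methyl vinyl sulfone is a weak acceptor for the oxidopyranone, so the cycloaddition may be too slow, and loss of endo selectivity would invert the methyl stereocentre. Fallback, setting out from 3: the pyranone is combined under the same kind of amine catalysis (9-O-benzylcupreine or 9-O-benzylcupreidine, pseudoenantiomer chosen for the configuration of F1) with (E)-1-nitroprop-1-ene, a far stronger acceptor, which should give the endo-nitro lactone 4-hydroxy-7-methyl-8-nitro-2-oxabicyclo[2.2.2]oct-5-en-3-one F1 (methyl syn to the lactone bridge). Radical denitration (Bu3SnH, AIBN, toluene, 80–110 °C), for which the bridgehead oxygen again excludes elimination, leads back to 5.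

Step 7. The α-methyl aldehyde may epimerise before ring closure, facial control at the new carbinol may be poor, and the aldol may dehydrate. Fallback, setting out from 9: metal-free enamine aldolisation with proline (enantiomer chosen for the 2S,3R product) in DMSO (Houk–List transition state, new OH anti to the formyl group) should give the 3-epimeric aldol F2. It is acetalised (HC(OMe)3, MeOH, PPTS) to the 3-epimeric acetal F3 and oxidised with Dess–Martin periodinane to the β-hydroxy ketone F4. A Narasaka–Prasad reduction (Et2BOMe, NaBH4, THF/MeOH, −78 °C; external hydride on the boron chelate of the tertiary OH and the ketone) then sets the secondary OH syn to the tertiary one and returns to 11. This makes the carbinol configuration independent of the aldol.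

Step 14. Cross-metathesis between two hindered alkenes (a quaternary allylic carbon on one partner, a branched allylic carbon flanked by two acetates on the other) may not turn over. Fallback, setting out from 14: the coupling is moved one stage earlier, to the free diol, where the alkene is less crowded and the neighbouring hydroxyl can assist the ruthenium carbene. Cross-metathesis of 14 with 17 (same catalyst) should give the diol enone F5, and double acetylation (Ac2O, DMAP, Et3N) returns to 18.

**Further compounds**

F1 | step 2 | 4-hydroxy-7-methyl-8-nitro-2-oxabicyclo[2.2.2]oct-5-en-3-one (nitro endo, methyl syn to the lactone bridge) | O=C1O[C@H]2C=C[C@]1(O)[C@H]([N+](=O)[O-])[C@H]2C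
F2 | step 7 | 3-epimer of 10 (3-OH trans to the formyl group) | CON(C)C(=O)[C@@]1(O)C[C@@H](C)[C@@H](O)[C@@H]1C=O
F3 | step 7 | 3-epimer of 11 | CON(C)C(=O)[C@@]1(O)C[C@@H](C)[C@@H](O)[C@@H]1C(OC)OC
F4 | step 7 | 2-(dimethoxymethyl)-1-hydroxy-N-methoxy-N,4-dimethyl-3-oxocyclopentane-1-carboxamide | CON(C)C(=O)[C@@]1(O)C[C@@H](C)C(=O)[C@@H]1C(OC)OC
F5 | step 14 | 2-(dimethoxymethyl)-1-hydroxy-1-[(1R,2R,3E)-1-hydroxy-2,5,5-trimethyl-6-oxohept-3-en-1-yl]-4-methylcyclopentan-3-yl benzoate | O[C@H]([C@H](C)/C=C/C(C)(C)C(C)=O)[C@@]1(O)C[C@@H](C)[C@H](OC(=O)c2ccccc2)[C@@H]1C(OC)OC
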